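# Proposed synthesis of 2-(1-hydroxy-4-oxocyclohexyl)ethyl hexadecanoate (11)

## The problem

The target 11 is a single six-membered carbocycle. Counting from the carbinol carbon, C1 is fully substituted and carries a free tertiary hydroxyl and a two-carbon arm ending in a palmitate ester, and C4 is a ketone. C1 and C4 lie on a mirror plane, so 11 has no stereocentre; any stereocentre met on the way is transient, may be racemic, and neither needs nor offers control. The task is therefore constitutional: build an oxygenated quaternary carbon with the arm attached, place two ring oxygens 1,4 to each other at different oxidation levels, and acylate only the primary of three oxygen functions. Several groups are fragile. The tertiary alcohol is acid-labile, and at the stage of a 4-hydroxycyclohex-2-enone its loss is driven by aromatisation to a para-substituted phenol. A free primary hydroxyl on the arm would add in conjugate fashion to such an enone, so it must stay masked until the ring is saturated. The long-chain ester is cleaved by hydroxide or alkoxide and is best attached last, and the route passes through a bicyclic peroxide that must be kept cold and dilute. The enabling feature is that the oxygens on C1 and C4 sit directly across the ring, the distance that one molecule of dioxygen (5) spans when it adds to the termini of a cyclohexa-1,3-diene. Both oxygens can therefore come from one molecule of 5 through the 1,2-dioxine ring of a 2,3-dioxabicyclo[2.2.2]oct-5-ene. In that peroxide C1 bears no hydrogen and C4 bears exactly one, so base-induced O–O cleavage can only give the ketone at C4 and the alcohol at C1.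

## Retrosynthesis

**Ester C–O bond.** Target 11 is cut at the acyl–oxygen bond into keto diol 9 and palmitoyl chloride 10. Putting this last keeps the base-sensitive, lipophilic ester away from the aqueous carbonate and amine base used earlier. Carrying the ester from the start would also need a boron reagent that cannot be bought. Compound 9 is sixteen carbons simpler, and the forward step must only tell a primary from a tertiary hydroxyl.

**Alkene and benzyl ether in one reduction.** Compound 9 is traced to racemic hydroxy enone 7 by restoring the C2=C3 double bond and an O-benzyl group on the arm. One hydrogenation removes both, passing through saturated benzyl ether 8, so the protecting group costs no step. A silyl ether would need a separate acid or fluoride step on an acid-sensitive carbinol. The benzyl group must survive aqueous base, photooxygenation and amine base, and must stay on until the alkene is gone.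

**O–O bond.** In 7 the C4 ketone oxygen and the C1 hydroxyl oxygen are rejoined, with a hydrogen returned to C4, to give endoperoxide 6. The forward Kornblum–DeLaMare fragmentation is an isomerisation and needs neither reductant nor oxidant. The neighbouring option, reduction to an ene-diol and then oxidation of the secondary allylic alcohol, spends two redox steps for the same result. Regiochemistry is fixed by constitution, since only C4 carries a removable hydrogen. The base must take a bridgehead hydrogen of a rigid bicycle without dehydrating 7.

**Two C–O bonds, the key cut.** Compound 6 is cut at C1–O and C4–O into diene 4 and dioxygen 5. This removes every ring oxygen at once and leaves a hydrocarbon diene whose only heteroatom is the ether of the arm. Other ways from 4 to the same 1,4-dioxygen pattern (epoxidation and allylic transposition) take three or four steps. The forward reaction must channel photoexcited 5 into [4+2] addition and not into ene reactions. It also needs regiochemically pure 4, because a 2-substituted diene would put neither oxygen on the substituted carbon.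

**Ring–arm bond.** Diene 4 is cut between C1 (sp2) and the first carbon of the arm into dienyl triflate 2 and alkyltrifluoroborate 3. 1,2-Addition to enone 1 followed by dehydration would give a mixture of diene regioisomers, and a 2-alkoxyethyl Grignard or lithium reagent fragments by β-elimination. The triflate fixes the position of the new bond and 3 is a bench-stable salt. The coupling must outrun β-hydride and β-alkoxide loss from the alkylpalladium intermediate and must not isomerise the diene.

**Enol triflate.** Triflate 2 derives from cyclohex-2-en-1-one 1 by O-sulfonylation and loss of a proton from C4 (the γ-carbon). The carbonyl carbon of 1 becomes C1 of the target and the γ-carbon becomes C4. The forward step must give the linear dienyl triflate and not the cross-conjugated isomer that arises by proton loss from C6.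

## Roads not taken

**Alternative 1: Prins route.** The cut is between the two carbons of the arm and at C1–O, giving 4-methylenecyclohexan-1-one A1 and two molecules of formaldehyde A2.
- Forward key step: acid-activated A2 is attacked by the exocyclic methylene carbon of A1, the tertiary cation at C1 is captured by the oxygen of a second A2, and the spiro formal 1,3-dioxaspiro[5.5]undecan-9-one A3 closes. Acidic cleavage of the formal would give 9, and the acylation of step 6 would finish.
- Merits: three steps from A1, no peroxide, no photochemistry, and the ketone is present from the start.
- Weak points: the C1 cation can lose a proton to give unsaturated homoallylic alcohols instead of being trapped. A1 has an enolisable ketone that can itself condense with A2 under the same acid. The 1,3-dioxane formal is a very robust acetal, so freeing 9 needs strong acid and a scavenger for A2, conditions under which the tertiary alcohol can ionise again. A1 is also costlier than 1.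
- Comparison: in step count this road is clearly better, about half the length. The chosen plan sets against it that both oxygens are placed by mechanism and not by the partitioning of a cation, and that no intermediate carrying the tertiary alcohol meets strong acid.

**Alternative 2: Cathodic ketone–acrylate coupling.** The cut is the ring bond C1–C2, followed by the ring bond C4–C5 next to the future ketone, giving methyl 6-(benzyloxy)-4-oxohexanoate A4 and methyl acrylate A5.
- Forward key step: cathodic electron transfer to A4 gives a ketyl radical anion that adds to the β-carbon of A5. The tertiary alkoxide then lactonises to methyl 3-(2-(2-(benzyloxy)ethyl)-5-oxotetrahydrofuran-2-yl)propanoate A6.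
- Continuation: a Dieckmann condensation between the two equal three-carbon arms would release the C1 alkoxide and give methyl 5-(2-(benzyloxy)ethyl)-5-hydroxy-2-oxocyclohexane-1-carboxylate A7. Dealkoxycarbonylation would give 8, where the chosen endgame takes over.
- Merits: the quaternary carbinol is made directly in a C–C bond formation, electricity replaces a stoichiometric reductant, and no peroxide is handled.
- Weak points: A4 is not purchasable and is a β-alkoxy ketone that can lose its benzyloxy group by β-elimination in a basic catholyte. Hydrodimerisation of A5 and reduction or pinacol coupling of A4 compete with the cross-coupling. The Dieckmann step is reversible and the decarboxylation heats a tertiary alcohol. The count is at least seven steps plus those to A4.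
- Comparison: this road is longer and assembles a ring that can be bought. Its real advantage is a peroxide-free, light-free sequence, against which the chosen plan sets brevity and only a short, cold, dilute lifetime for peroxide 6.

**Alternative 3: [3+3] annulation.** The cut is at the ring bonds C2–C3 and C5–C6. Acetone N,N-dimethylhydrazone A8 serves as a three-carbon 1,3-dianion equivalent, and 2-(2-(benzyloxy)ethyl)-2-(chloromethyl)oxirane A9 as the 1,3-dielectrophile carrying C1 and its oxygen.
- Forward key step: the lithium azaenolate of A8 alkylates A9, a second deprotonation at the other methyl group follows, and the new azaenolate opens the epoxide at its CH2 terminus. The ring closes as 4-(2-(benzyloxy)ethyl)-4-hydroxycyclohexan-1-one N,N-dimethylhydrazone A10, and hydrazone hydrolysis gives 8.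
- Merits: convergent and redox-neutral, both oxygens arrive at their final oxidation levels, and no peroxide is handled. Chloride displacement and epoxide opening with re-closure lead to the same first alkylation product.
- Weak points: A9 is not purchasable and takes several steps. The second deprotonation must occur at the remote methyl and not at the alkylated carbon. The ring closure is a six-membered endo-mode epoxide opening with a strained trajectory, so intermolecular oligomerisation competes.
- Comparison: this road is at least as good in redox economy and needs no light. With the steps to A9 it is longer, and the chosen plan sets against it two purchasable partners and a key step whose ring size and oxygen placement are fixed by the cycloaddition.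

Key step: step 3

Remark on the chemistry: salt 3 is treated as purchasable, 6 and 7 are racemic with one enantiomer drawn, and ring positions in the discussion are counted from the carbinol carbon (C1) to the ketone carbon (C4), while systematic names keep their own locants.

## Route

Step 1
Reactants: 1 cyclohex-2-en-1-one
Product: 2 cyclohexa-1,3-dien-1-yl trifluoromethanesulfonate
Conditions: Tf2O, 2,6-di-tert-butyl-4-methylpyridine, CH2Cl2, 0 °C to rt
Reagents that add atoms: trifluoromethanesulfonic anhydride (Tf2O), O=S(=O)(OS(=O)(=O)C(F)(F)F)C(F)(F)F
Why: Thermodynamic dienyl triflate formation from an enone: O-sulfonylation of the carbonyl gives a triflyloxy allyl cation, and the hindered, non-nucleophilic pyridine removes the γ-proton at C4 to give the linear, through-conjugated dienyl triflate, as is established for cyclic enones under these conditions. Amide bases, which deprotonate C6 and lead to the cross-conjugated isomer, are avoided; no stereocentre is formed.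

Step 2
Reactants: 2 cyclohexa-1,3-dien-1-yl trifluoromethanesulfonate; 3 potassium (2-(benzyloxy)ethyl)trifluoroborate
Product: 4 ((2-(cyclohexa-1,3-dien-1-yl)ethoxy)methyl)benzene
Conditions: PdCl2(dppf) (cat.), Cs2CO3, THF/H2O, 65 °C, degassed
Reagents that add atoms: none
Why: B-alkyl Suzuki–Miyaura cross-coupling of a primary alkyltrifluoroborate with an alkenyl triflate: zerovalent palladium inserts into the C–OTf bond, the alkyl group is transferred from boron after slow hydrolysis of the BF3K group, and reductive elimination forms the C1–CH2 bond. The wide-bite-angle dppf ligand speeds reductive elimination over β-hydride or β-alkoxide loss, and the benzyl ether is a spectator.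

Step 3
Reactants: 4 ((2-(cyclohexa-1,3-dien-1-yl)ethoxy)methyl)benzene; 5 dioxygen
Product: 6 rac-(1S,4S)-1-(2-(benzyloxy)ethyl)-2,3-dioxabicyclo[2.2.2]oct-5-ene
Conditions: O2, tetraphenylporphyrin (cat.), visible light, CH2Cl2, −20 °C
Reagents that add atoms: none
Why: Energy transfer from the photoexcited porphyrin converts 5 into its singlet state, a small electrophilic dienophile that adds to the diene of 4 in a concerted, suprafacial [4+2] cycloaddition. The closest known reaction is the dye-sensitised photooxygenation of α-terpinene to ascaridole, the same change on the same ring type. The 1,2-dioxine ring (C1, O, O, C4, C3, C2) is closed by cycloaddition, both C–O bonds forming in one step, which also creates the 2,3-dioxabicyclo[2.2.2]octene skeleton. The two new stereocentres are the bridgeheads C1 and C4; their relative configuration is fixed by the two-atom bridge, which can only span one face, and because the two faces of 4 are enantiotopic, 6 forms as a racemate. The selectivity needed is [4+2] addition over ene reaction at the allylic hydrogens of C5, C6 and the first side-chain carbon; there is no regiochemical question because 5 is symmetrical. It is secured by the ring-locked s-cis diene, whose termini lie at the right distance for O2, by the electron-rich trisubstituted C1 terminus, and by low temperature in a non-polar solvent, which favours the cycloaddition with its low activation enthalpy. The benzyl ether does not react with singlet oxygen under these conditions.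

Step 4
Reactants: 6 rac-(1S,4S)-1-(2-(benzyloxy)ethyl)-2,3-dioxabicyclo[2.2.2]oct-5-ene
Product: 7 racemic 4-(2-(benzyloxy)ethyl)-4-hydroxycyclohex-2-en-1-one
Conditions: Et3N, CH2Cl2, 0 °C to rt
Reagents that add atoms: none
Why: Kornblum–DeLaMare rearrangement: the amine removes the only hydrogen on a peroxide-bearing carbon (C4–H) while the weak O–O bond breaks in an E2-like manner, giving the C4 ketone and, after proton transfer, the C1 tertiary alcohol. C1 has no hydrogen, so the opposite regiochemistry is impossible; the C4 stereocentre is destroyed and C1 remains as a racemic centre.

Step 5
Reactants: 7 racemic 4-(2-(benzyloxy)ethyl)-4-hydroxycyclohex-2-en-1-one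
Product: 9 4-hydroxy-4-(2-hydroxyethyl)cyclohexan-1-one, via saturated benzyl ether 8 (not isolated)
Conditions: H2 (1 atm), Pd/C, EtOAc, rt
Reagents that add atoms: none
Why: Heterogeneous catalytic hydrogenation with hydrogenolysis: the conjugated C=C is saturated first to give 8, then the benzyl C–O bond is cleaved, so the freed primary hydroxyl never coexists with the enone and cannot add to it. Neutral EtOAc avoids dehydration of the tertiary alcohol, and saturation makes the two ring branches at the carbinol carbon identical, so 9 is achiral.

Step 6
Reactants: 9 4-hydroxy-4-(2-hydroxyethyl)cyclohexan-1-one; 10 palmitoyl chloride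
Product: 11 2-(1-hydroxy-4-oxocyclohexyl)ethyl hexadecanoate
Conditions: pyridine, CH2Cl2, 0 °C
Reagents that add atoms: none
Why: Nucleophilic acyl substitution (O-acylation with an acid chloride): the unhindered primary hydroxyl reacts far faster than the tertiary one, and pyridine takes up the HCl. With about one equivalent of 10 and no added acylation catalyst the tertiary alcohol and the ketone are left alone; 11 has no stereocentre.

## Compound list

1 | cyclohex-2-en-1-one | O=C1C=CCCC1 | starting material
2 | cyclohexa-1,3-dien-1-yl trifluoromethanesulfonate | O=S(=O)(OC1=CC=CCC1)C(F)(F)F | intermediate
3 | potassium (2-(benzyloxy)ethyl)trifluoroborate | [K+].F[B-](F)(F)CCOCc1ccccc1 | starting material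
4 | ((2-(cyclohexa-1,3-dien-1-yl)ethoxy)methyl)benzene (benzyl 2-(cyclohexa-1,3-dien-1-yl)ethyl ether) | C1(CCOCc2ccccc2)=CC=CCC1 | intermediate
5 | dioxygen | O=O | starting material
6 | rac-(1S,4S)-1-(2-(benzyloxy)ethyl)-2,3-dioxabicyclo[2.2.2]oct-5-ene (racemic, one enantiomer drawn) | C(COCc1ccccc1)[C@]12OO[C@H](C=C1)CC2 | intermediate
7 | racemic 4-(2-(benzyloxy)ethyl)-4-hydroxycyclohex-2-en-1-one (S enantiomer drawn) | C(COCc1ccccc1)[C@]1(O)C=CC(=O)CC1 | intermediate
8 | 4-(2-(benzyloxy)ethyl)-4-hydroxycyclohexan-1-one (achiral, not isolated) | O=C1CCC(O)(CCOCc2ccccc2)CC1 | intermediate
9 | 4-hydroxy-4-(2-hydroxyethyl)cyclohexan-1-one (achiral) | O=C1CCC(O)(CCO)CC1 | intermediate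
10 | palmitoyl chloride (hexadecanoyl chloride) | CCCCCCCCCCCCCCCC(=O)Cl | starting material
11 | 2-(1-hydroxy-4-oxocyclohexyl)ethyl hexadecanoate (achiral) | CCCCCCCCCCCCCCCC(=O)OCCC1(O)CCC(=O)CC1 | target

## Step count and risk

Total: 6 steps. Longest linear sequence: 6 steps (1 → 2 → 4 → 6 → 7 → 9 → 11).

**Step 3 (key step).**
- Risk: singlet oxygen may be diverted into ene reactions at the allylic C–H bonds of C6, C5 and the side chain, because the C1 terminus is trisubstituted and flanked by three allylic positions. The resulting hydroperoxides can dehydrate and aromatise the ring. The peroxide bridge can also rearrange thermally or photochemically if the solution warms or is concentrated.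
- Fallback, from 4 back to the route at 7 with two-electron oxidants only: the more substituted C1=C2 bond of 4 is epoxidised with mCPBA (NaHCO3, CH2Cl2, 0 °C) to 6-(2-(benzyloxy)ethyl)-7-oxabicyclo[4.1.0]hept-2-ene F1. Pd(PPh3)4-catalysed 1,4-opening with acetic acid in THF follows: zerovalent palladium ionises the allylic C–O bond, and acetate attacks the distal allyl terminus anti to the metal. This gives cis-4-(2-(benzyloxy)ethyl)-4-hydroxycyclohex-2-en-1-yl acetate F2. Methanolysis (K2CO3, MeOH) gives cis-1-(2-(benzyloxy)ethyl)cyclohex-2-ene-1,4-diol F3, and MnO2 in CH2Cl2 oxidises the secondary allylic alcohol to 7. The cost is two extra steps.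

**Step 1.**
- Risk: regiochemical leakage through proton loss from C6 instead of C4. The cross-conjugated triflate would carry through step 2 to a 2-substituted diene whose endoperoxide has the wrong connectivity. Material may also be lost through volatility and hydrolysis of the small triflate.
- Fallback, from 3 back to the route at 4: salt 3 is coupled under the conditions of step 2 with purchasable 3-oxocyclohex-1-en-1-yl trifluoromethanesulfonate F4, whose triflate position is unambiguous, to give 3-(2-(benzyloxy)ethyl)cyclohex-2-en-1-one F5. Condensation with 4-methylbenzenesulfonohydrazide in MeOH gives N'-(3-(2-(benzyloxy)ethyl)cyclohex-2-en-1-ylidene)-4-methylbenzenesulfonohydrazide F6. A Shapiro reaction (LiN(iPr)2 or MeLi, THF, −78 °C to rt, then water) removes an α′-hydrogen at C6, expels sulfinate and N2, and after protonation of the vinyllithium gives 4. The new double bond lies regiospecifically between the former carbonyl carbon and C6.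

**Step 2.**
- Risk: β-alkoxide elimination from the 2-(benzyloxy)ethylpalladium intermediate, or protodeboronation of 3, may compete with the slow sp3 transmetalation. Palladium hydride species may also shift or dehydrogenate the diene.
- Fallback, from 2 back to the route at 4: the arm is introduced at the ester oxidation level, so that no β-alkoxyalkyl metal species occurs. Pd(PPh3)4-catalysed Negishi-type coupling of 2 with the zinc enolate BrZnCH2CO2tBu in THF gives tert-butyl 2-(cyclohexa-1,3-dien-1-yl)acetate F7. LiAlH4 in Et2O at 0 °C reduces it to 2-(cyclohexa-1,3-dien-1-yl)ethan-1-ol F8, and NaH with benzyl bromide in THF gives 4.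

**Step 4.**
- Risk: deprotonation at the bridgehead of the rigid bicycle may be slow. More forcing base then promotes dehydration of 7 and aromatisation to a para-substituted phenol.
- Fallback, from 6 to the route's end at 11, reversing the redox order: exhaustive hydrogenation of 6 (H2, Pd/C, EtOAc) cleaves the O–O bond with retention at both carbons, saturates the alkene and removes the benzyl group, giving cis-1-(2-hydroxyethyl)cyclohexane-1,4-diol F9. Acylation of the primary hydroxyl with 10 (2,4,6-collidine, CH2Cl2, −40 °C) gives 2-(cis-1,4-dihydroxycyclohexyl)ethyl hexadecanoate F10. Oxidation of the remaining secondary alcohol with Dess–Martin periodinane (NaHCO3, CH2Cl2) gives 11. The price is a primary-over-secondary acylation, which is less clear-cut than the primary-over-tertiary one of step 6.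

## Further compounds

F1 | step 3 | 6-(2-(benzyloxy)ethyl)-7-oxabicyclo[4.1.0]hept-2-ene (racemic, cis-fused, one enantiomer drawn) | C(COCc1ccccc1)[C@]12CCC=C[C@H]1O2
F2 | step 3 | cis-4-(2-(benzyloxy)ethyl)-4-hydroxycyclohex-2-en-1-yl acetate (racemic, one enantiomer drawn) | O[C@]1(CCOCc2ccccc2)C=C[C@H](OC(C)=O)CC1
F3 | step 3 | cis-1-(2-(benzyloxy)ethyl)cyclohex-2-ene-1,4-diol (racemic, one enantiomer drawn) | O[C@]1(CCOCc2ccccc2)C=C[C@H](O)CC1
F4 | step 1 | 3-oxocyclohex-1-en-1-yl trifluoromethanesulfonate | O=C1C=C(OS(=O)(=O)C(F)(F)F)CCC1
F5 | step 1 | 3-(2-(benzyloxy)ethyl)cyclohex-2-en-1-one | O=C1C=C(CCOCc2ccccc2)CCC1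
F6 | step 1 | N'-(3-(2-(benzyloxy)ethyl)cyclohex-2-en-1-ylidene)-4-methylbenzenesulfonohydrazide (C=N geometry not controlled) | Cc1ccc(cc1)S(=O)(=O)NN=C1C=C(CCOCc2ccccc2)CCC1
F7 | step 2 | tert-butyl 2-(cyclohexa-1,3-dien-1-yl)acetate | CC(C)(C)OC(=O)CC1=CC=CCC1
F8 | step 2 | 2-(cyclohexa-1,3-dien-1-yl)ethan-1-ol | OCCC1=CC=CCC1
F9 | step 4 | cis-1-(2-hydroxyethyl)cyclohexane-1,4-diol (achiral) | O[C@]1(CCO)CC[C@H](O)CC1
F10 | step 4 | 2-(cis-1,4-dihydroxycyclohexyl)ethyl hexadecanoate (achiral) | CCCCCCCCCCCCCCCC(=O)OCC[C@@]1(O)CC[C@H](O)CC1
A1 | alternative 1 | 4-methylenecyclohexan-1-one | C=C1CCC(=O)CC1
A2 | alternative 1 | formaldehyde | C=O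
A3 | alternative 1 | 1,3-dioxaspiro[5.5]undecan-9-one | O=C1CCC2(CC1)CCOCO2
A4 | alternative 2 | methyl 6-(benzyloxy)-4-oxohexanoate | COC(=O)CCC(=O)CCOCc1ccccc1
A5 | alternative 2 | methyl acrylate | C=CC(=O)OC
A6 | alternative 2 | methyl 3-(2-(2-(benzyloxy)ethyl)-5-oxotetrahydrofuran-2-yl)propanoate (racemic) | COC(=O)CCC1(CCOCc2ccccc2)CCC(=O)O1
A7 | alternative 2 | methyl 5-(2-(benzyloxy)ethyl)-5-hydroxy-2-oxocyclohexane-1-carboxylate (mixture of stereoisomers) | COC(=O)C1CC(O)(CCOCc2ccccc2)CCC1=O
A8 | alternative 3 | acetone N,N-dimethylhydrazone | CC(C)=NN(C)C
A9 | alternative 3 | 2-(2-(benzyloxy)ethyl)-2-(chloromethyl)oxirane (racemic) | ClCC1(CCOCc2ccccc2)CO1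
A10 | alternative 3 | 4-(2-(benzyloxy)ethyl)-4-hydroxycyclohexan-1-one N,N-dimethylhydrazone | CN(C)N=C1CCC(O)(CCOCc2ccccc2)CC1
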